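**Plan**

- Numbering: C6 is the aminal CH bonded to the pyrrole N; C10 is the quaternary aminal carbon shared by the pyrrolidine, pyrazinone and imidazolidinone rings.
- Retrosynthesis: cut both C–Br bonds, then N(pyrrole)–C6 (pyrazinone ring, N-acyliminium closure), then N–C10 of the imidazolidinone (C–H amination), then C6–N(urea) (N-alkylation) and the amide bond. This leads back to D-prolinol, N-Boc-pyrrole-2-carboxylic acid and a sulfamoyl urea.
- Forward ring order: pyrrolidine and pyrrole are bought. The imidazolidinone is closed by Rh-nitrenoid insertion into C10–H to give a spiro aminal. The pyrazinone is closed last by the pyrrole N attacking C6. Bromine is introduced at the end.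
- Enabling feature: C10 is a proline α-carbon in which N stands where H was, and the N–C(=O)–N unit bridges C6 and C10. A urea nitrene tethered through the nitrogen on C6 therefore reaches C10–H through a five-membered transition state.
- Stereochemistry: C10 comes from (R)-prolinol and the insertion proceeds with retention. C6 is fixed in the last ring closure, because the three-atom tether from the amide N can reach only the cis face.

Key step: step 6

Remark: bromination is placed last on the assumption that zinc (step 7) could reduce pyrrole C–Br bonds. N-(2,2,2-Trichloroethoxysulfonyl)urea is prepared in step 4 rather than assumed to be purchasable.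

**Step 1**
Reactants: 1 1-(tert-butoxycarbonyl)-1H-pyrrole-2-carboxylic acid; 2 (R)-pyrrolidin-2-ylmethanol (D-prolinol)
Product: 4 tert-butyl 2-{[(2R)-2-(hydroxymethyl)pyrrolidin-1-yl]carbonyl}-1H-pyrrole-1-carboxylate, via tert-butyl 2-(1H-imidazol-1-ylcarbonyl)-1H-pyrrole-1-carboxylate 3 (not isolated)
Conditions: CDI, THF, rt; then 2, rt → 40 °C
Reagents that add atoms: none
Why: CDI amide coupling, in which the acyl imidazolide acylates the secondary amine of 2 in preference to the hydroxyl; the pyrrole N-Boc group keeps the pyrrole N from closing onto the aldehyde made in step 2.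

**Step 2**
Reactants: 4
Product: 5 tert-butyl 2-{[(2R)-2-formylpyrrolidin-1-yl]carbonyl}-1H-pyrrole-1-carboxylate
Conditions: IBX, DMSO, rt
Reagents that add atoms: none
Why: IBX oxidation of a primary alcohol to the aldehyde under non-basic conditions, which should leave the α-stereocentre of the N-acylprolinal intact.

**Step 3**
Reactants: 5
Product: 6 tert-butyl 2-{[(2R)-2-(dimethoxymethyl)pyrrolidin-1-yl]carbonyl}-1H-pyrrole-1-carboxylate
Conditions: HC(OMe)3, MeOH, PPTS (cat.), rt
Reagents that add atoms: trimethyl orthoformate, COC(OC)OC; methanol, CO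
Why: Acid-catalysed acetalisation with the orthoformate as water scavenger; PPTS is expected to be too weak to cleave the pyrrole N-Boc group or to enolise the aldehyde.

**Step 4**
Reactants: 7 2,2,2-trichloroethyl sulfamate
Product: 9 2,2,2-trichloroethyl N-carbamoylsulfamate [N-(2,2,2-trichloroethoxysulfonyl)urea], via 2,2,2-trichloroethyl N-[(trichloroacetyl)carbamoyl]sulfamate 8 (not isolated)
Conditions: Cl3CC(O)NCO, CH2Cl2, 0 °C → rt; then MeOH, Et3N, rt; aq. HCl work-up
Reagents that add atoms: trichloroacetyl isocyanate, O=C=NC(=O)C(Cl)(Cl)Cl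
Why: Addition of the sulfamate N–H to the strongly electrophilic acyl isocyanate followed by methanolysis of the trichloroacetyl group, the standard acyl isocyanate route to primary carbamates and ureas.

**Step 5**
Reactants: 6; 9
Product: 11 tert-butyl 2-{[(2R)-2-{[carbamoyl(2,2,2-trichloroethoxysulfonyl)amino](methoxy)methyl}pyrrolidin-1-yl]carbonyl}-1H-pyrrole-1-carboxylate (mixture of C6 epimers), via tert-butyl 2-{[(2R)-2-[chloro(methoxy)methyl]pyrrolidin-1-yl]carbonyl}-1H-pyrrole-1-carboxylate 10 (not isolated)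
Conditions: AcCl, ZnBr2 (1 mol %), CH2Cl2, 0 °C → rt, concentrate; then 9, K2CO3, MeCN, 0 °C → rt
Reagents that add atoms: none
Why: Acetal-to-α-chloro-ether exchange followed by SN1-type N-alkylation of the sulfonylurea anion at its acidic sulfonyl nitrogen (the site that reacts in Mitsunobu alkylations of such ureas); the C6 configuration is irrelevant because C6 becomes planar again in step 7.

**Step 6**
Reactants: 11
Product: 13 tert-butyl 2-{[(5R)-4-methoxy-2-oxo-3-(2,2,2-trichloroethoxysulfonyl)-1,3,6-triazaspiro[4.4]nonan-6-yl]carbonyl}-1H-pyrrole-1-carboxylate (C4 epimers; spiro C5 = C10), via the N-(phenyl-λ3-iodanylidene) derivative of 11 (iodine(III) imide) 12 (not isolated)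
Conditions: Rh2(esp)2 (2 mol %), PhI(OAc)2, MgO, toluene, 40 °C
Reagents that add atoms: none
Why: PhI(OAc)2 converts the primary carbamoyl NH2 into the iodine(III) imide 12, from which Rh2(esp)2 forms a Rh-bound carbamoyl nitrenoid that inserts into the tertiary C10–H bond through a concerted, asynchronous three-centre transition state. The closest known reaction type is the Rh-catalysed intramolecular C–H amination of N-(trichloroethoxysulfonyl)ureas R–N(SO2OCH2CCl3)–C(O)NH2 at tertiary C–H bonds to give imidazolidin-2-ones. The imidazolidinone closes by 1,5-insertion (ring N–C(=O)–N–C6–C10) and this creates the spiro aminal. C10 is the only stereocentre formed and it is set with retention, because nitrogen enters where the hydrogen of the D-prolinol-derived carbon stood; both C6 epimers can react since the tether is acyclic. The step needs site selectivity against the OCH3 and C9–H bonds (six-membered insertions) and against the pyrrole; it should be secured by the preference of urea nitrenoids for five-membered rings and tertiary α-amido C–H bonds, and by the two acceptor groups (N-Boc, 2-carbonyl) on the pyrrole.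

**Step 7**
Reactants: 13
Product: 18 (6S,10R)-phakellstatin (the debromo tetracycle), via (5R)-6-{[1-(tert-butoxycarbonyl)pyrrol-2-yl]carbonyl}-4-methoxy-2-oxo-1,3,6-triazaspiro[4.4]nonane-3-sulfonic acid 14 (not isolated), via tert-butyl 2-{[(5R)-4-methoxy-2-oxo-1,3,6-triazaspiro[4.4]nonan-6-yl]carbonyl}-1H-pyrrole-1-carboxylate 15 (not isolated), via (5R)-4-methoxy-6-(1H-pyrrol-2-ylcarbonyl)-1,3,6-triazaspiro[4.4]nonan-2-one 16 (not isolated), via (5R)-6-(1H-pyrrol-2-ylcarbonyl)-1,3,6-triazaspiro[4.4]non-3-en-2-one 17 (not isolated)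
Conditions: Zn dust, AcOH/MeOH, rt; filter, concentrate; then TFA/CH2Cl2/H2O, 0 °C → rt
Reagents that add atoms: none
Why: Zinc fragments the trichloroethyl sulfamate ester reductively and acid hydrolyses the N-sulfonate, after which TFA removes the pyrrole N-Boc group and ionises the N,O-acetal to the cyclic N-acyliminium ion (protonated 17), which has no β-hydrogen at C10 and is captured by the pyrrole N in a 6-exo N-acyliminium closure that can only give the cis-fused ring and so sets C6.

**Step 8**
Reactants: 18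
Product: 19 (6S,10R)-dibromophakellstatin (target)
Conditions: NBS (2 equiv), DMF, 0 °C → rt, dark
Reagents that add atoms: N-bromosuccinimide, O=C1CCC(=O)N1Br
Why: Electrophilic aromatic bromination; in a 1-alkyl-2-acylpyrrole positions 4 and 5 are the most reactive, so two equivalents of NBS should give the 4,5-dibromide and leave C3 next to the carbonyl free.

**Compound list**

1 | 1-(tert-butoxycarbonyl)-1H-pyrrole-2-carboxylic acid | CC(C)(C)OC(=O)n1cccc1C(=O)O | starting material
2 | (R)-pyrrolidin-2-ylmethanol (D-prolinol) | OC[C@H]1CCCN1 | starting material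
3 | tert-butyl 2-(1H-imidazol-1-ylcarbonyl)-1H-pyrrole-1-carboxylate (formed in situ) | CC(C)(C)OC(=O)n1cccc1C(=O)n1ccnc1 | intermediate
4 | tert-butyl 2-{[(2R)-2-(hydroxymethyl)pyrrolidin-1-yl]carbonyl}-1H-pyrrole-1-carboxylate | CC(C)(C)OC(=O)n1cccc1C(=O)N1CCC[C@@H]1CO | intermediate
5 | tert-butyl 2-{[(2R)-2-formylpyrrolidin-1-yl]carbonyl}-1H-pyrrole-1-carboxylate | CC(C)(C)OC(=O)n1cccc1C(=O)N1CCC[C@@H]1C=O | intermediate
6 | tert-butyl 2-{[(2R)-2-(dimethoxymethyl)pyrrolidin-1-yl]carbonyl}-1H-pyrrole-1-carboxylate | CC(C)(C)OC(=O)n1cccc1C(=O)N1CCC[C@@H]1C(OC)OC | intermediate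
7 | 2,2,2-trichloroethyl sulfamate | NS(=O)(=O)OCC(Cl)(Cl)Cl | starting material
8 | 2,2,2-trichloroethyl N-[(trichloroacetyl)carbamoyl]sulfamate (formed in situ) | O=C(NC(=O)C(Cl)(Cl)Cl)NS(=O)(=O)OCC(Cl)(Cl)Cl | intermediate
9 | 2,2,2-trichloroethyl N-carbamoylsulfamate [N-(2,2,2-trichloroethoxysulfonyl)urea] | NC(=O)NS(=O)(=O)OCC(Cl)(Cl)Cl | intermediate
10 | tert-butyl 2-{[(2R)-2-[chloro(methoxy)methyl]pyrrolidin-1-yl]carbonyl}-1H-pyrrole-1-carboxylate (C6 epimers, formed in situ) | CC(C)(C)OC(=O)n1cccc1C(=O)N1CCC[C@@H]1C(Cl)OC | intermediate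
11 | tert-butyl 2-{[(2R)-2-{[carbamoyl(2,2,2-trichloroethoxysulfonyl)amino](methoxy)methyl}pyrrolidin-1-yl]carbonyl}-1H-pyrrole-1-carboxylate (C6 epimers) | CC(C)(C)OC(=O)n1cccc1C(=O)N1CCC[C@@H]1C(OC)N(C(N)=O)S(=O)(=O)OCC(Cl)(Cl)Cl | intermediate
12 | N-(phenyl-λ3-iodanylidene) derivative of 11, iodine(III) imide (formed in situ) | CC(C)(C)OC(=O)n1cccc1C(=O)N1CCC[C@@H]1C(OC)N(C(=O)N=Ic1ccccc1)S(=O)(=O)OCC(Cl)(Cl)Cl | intermediate
13 | tert-butyl 2-{[(5R)-4-methoxy-2-oxo-3-(2,2,2-trichloroethoxysulfonyl)-1,3,6-triazaspiro[4.4]nonan-6-yl]carbonyl}-1H-pyrrole-1-carboxylate (C4 epimers) | CC(C)(C)OC(=O)n1cccc1C(=O)N1CCC[C@@]12NC(=O)N(S(=O)(=O)OCC(Cl)(Cl)Cl)C2OC | intermediate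
14 | (5R)-6-{[1-(tert-butoxycarbonyl)pyrrol-2-yl]carbonyl}-4-methoxy-2-oxo-1,3,6-triazaspiro[4.4]nonane-3-sulfonic acid (formed in situ) | CC(C)(C)OC(=O)n1cccc1C(=O)N1CCC[C@@]12NC(=O)N(S(=O)(=O)O)C2OC | intermediate
15 | tert-butyl 2-{[(5R)-4-methoxy-2-oxo-1,3,6-triazaspiro[4.4]nonan-6-yl]carbonyl}-1H-pyrrole-1-carboxylate (formed in situ) | CC(C)(C)OC(=O)n1cccc1C(=O)N1CCC[C@@]12NC(=O)NC2OC | intermediate
16 | (5R)-4-methoxy-6-(1H-pyrrol-2-ylcarbonyl)-1,3,6-triazaspiro[4.4]nonan-2-one (formed in situ) | O=C(c1ccc[nH]1)N1CCC[C@@]12NC(=O)NC2OC | intermediate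
17 | (5R)-6-(1H-pyrrol-2-ylcarbonyl)-1,3,6-triazaspiro[4.4]non-3-en-2-one, cyclic N-acylimine, N-protonated under the conditions (formed in situ) | O=C(c1ccc[nH]1)N1CCC[C@@]12NC(=O)N=C2 | intermediate
18 | (6S,10R)-phakellstatin | O=C1N[C@H]2n3c(ccc3)C(=O)N3CCC[C@]23N1 | intermediate
19 | (6S,10R)-dibromophakellstatin | O=C1N[C@H]2n3c(cc(Br)c3Br)C(=O)N3CCC[C@]23N1 | target

**Count**

Total: 8 steps. Longest linear sequence: 7 steps (1, 2, 3, 5, 6, 7, 8); step 4 is a one-step side branch.

**Steps most likely to fail**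

Step 6 (key step). The insertion may be slow because the two σ-acceptor substituents on C6 lower the reactivity of C10–H. Nitrenoid decay or six-membered insertion into the O–CH3 group could then compete. If C–H cleavage and C–N formation become stepwise, configuration could leak. The fallback sets out from 5 and returns at 18; it replaces C–H amination by 1,2-diamination of an alkene and gives up the chiral-pool control. TFA removes the Boc group from 5 and the pyrrole N closes onto the aldehyde to give (10aR)-10-hydroxy-2,3,10,10a-tetrahydro-1H,5H-dipyrrolo[1,2-a:1',2'-d]pyrazin-5-one F1. Mesylation and elimination (MsCl, Et3N) should give the achiral enamide 2,3-dihydro-1H,5H-dipyrrolo[1,2-a:1',2'-d]pyrazin-5-one F2. An oxidative (3+2) annulation with N,N'-bis(benzyloxy)urea and PhI(OAc)2 (diaza-oxyallyl cation, a reaction type known for electron-rich C=C bonds such as C2=C3 of indoles) should give the racemic cis-fused 1,3-bis(benzyloxy)imidazolidinone tetracycle F3. SmI2 cleaves both N–O bonds to racemic phakellstatin, that is 18 together with its enantiomer (6R,10S)-phakellstatin F4. The two are separated by preparative HPLC on a chiral stationary phase, and 18 enters step 8.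

Step 5. The ambident sulfonylurea anion may be alkylated at oxygen instead of nitrogen. The α-chloro ether may also lose HCl towards an enol ether, which would erase the C10 stereocentre. The fallback sets out from 6 and returns at 11; it avoids the chloro ether and the ambident anion by assembling the urea on the substrate in two stages. Acid-catalysed transacetalisation of 6 with the neutral sulfamate 7 (CSA cat., CH2Cl2, 4 Å MS) should give the N,O-acetal sulfamate tert-butyl 2-{[(2R)-2-{methoxy[(2,2,2-trichloroethoxysulfonyl)amino]methyl}pyrrolidin-1-yl]carbonyl}-1H-pyrrole-1-carboxylate F5. Its sulfamate N–H is then carbamoylated with trichloroacetyl isocyanate to the N-[(trichloroacetyl)carbamoyl] derivative F6, which is not isolated and is cleaved with MeOH on neutral alumina to give 11.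

Step 7. The pyrrole may attack the N-acyliminium ion through C3 instead of N. The spiro aminal at C10 may also open reversibly under acid before the ring closes, which would erode the configuration. The fallback sets out from 13 and returns at 18; it closes the ring under base with an anionic nitrogen nucleophile and a neutral N-acylimine. After the zinc reduction and a brief aqueous acid treatment, 15 is isolated. Benzenesulfinic acid (CH2Cl2, MgSO4) exchanges the methoxy group for sulfinate to give tert-butyl 2-{[(5R)-2-oxo-4-(phenylsulfonyl)-1,3,6-triazaspiro[4.4]nonan-6-yl]carbonyl}-1H-pyrrole-1-carboxylate F7. K2CO3 in MeOH then removes the pyrrole Boc group to give (5R)-4-(phenylsulfonyl)-6-(1H-pyrrol-2-ylcarbonyl)-1,3,6-triazaspiro[4.4]nonan-2-one F8, expels sulfinate from the deprotonated urea to give 17, and the pyrrolide nitrogen adds to C6 to give 18.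

**Further compounds**

F1 | step 6 | (10aR)-10-hydroxy-2,3,10,10a-tetrahydro-1H,5H-dipyrrolo[1,2-a:1',2'-d]pyrazin-5-one (C10 epimers) | OC1n2cccc2C(=O)N2CCC[C@H]12
F2 | step 6 | 2,3-dihydro-1H,5H-dipyrrolo[1,2-a:1',2'-d]pyrazin-5-one (achiral enamide) | C1=C2CCCN2C(=O)c2cccn12
F3 | step 6 | racemic cis-fused N,N'-bis(benzyloxy)phakellstatin | O=C1N(OCc2ccccc2)C2n3cccc3C(=O)N3CCCC23N1OCc1ccccc1
F4 | step 6 | (6R,10S)-phakellstatin (enantiomer of 18) | O=C1N[C@@H]2n3c(ccc3)C(=O)N3CCC[C@@]23N1
F5 | step 5 | tert-butyl 2-{[(2R)-2-{methoxy[(2,2,2-trichloroethoxysulfonyl)amino]methyl}pyrrolidin-1-yl]carbonyl}-1H-pyrrole-1-carboxylate (C6 epimers) | CC(C)(C)OC(=O)n1cccc1C(=O)N1CCC[C@@H]1C(OC)NS(=O)(=O)OCC(Cl)(Cl)Cl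
F6 | step 5 | N-[(trichloroacetyl)carbamoyl] derivative of F5 (formed in situ) | CC(C)(C)OC(=O)n1cccc1C(=O)N1CCC[C@@H]1C(OC)N(C(=O)NC(=O)C(Cl)(Cl)Cl)S(=O)(=O)OCC(Cl)(Cl)Cl
F7 | step 7 | tert-butyl 2-{[(5R)-2-oxo-4-(phenylsulfonyl)-1,3,6-triazaspiro[4.4]nonan-6-yl]carbonyl}-1H-pyrrole-1-carboxylate (C4 epimers) | CC(C)(C)OC(=O)n1cccc1C(=O)N1CCC[C@@]12NC(=O)NC2S(=O)(=O)c1ccccc1
F8 | step 7 | (5R)-4-(phenylsulfonyl)-6-(1H-pyrrol-2-ylcarbonyl)-1,3,6-triazaspiro[4.4]nonan-2-one (formed in situ) | O=C(c1ccc[nH]1)N1CCC[C@@]12NC(=O)NC2S(=O)(=O)c1ccccc1
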